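The runs were generated by integration with constants of no real substance; noise was put on by code.

The reading that counted came 20 min after mixing: how much Uv had formed from the acidic substrate Qo and the electrophile Ze, at each of the charges of the base Ve listed here.

| setting | ochre | red | Wednesday's | Sunday's | Saturday's | Friday's | Thursday's |
|---|---|---|---|---|---|---|---|
| Qo | 0.14 M | 0.14 M | 0.14 M | 0.14 M | 0.14 M | 0.14 M | 0.14 M |
| Ve | 0.0014 M | 0.16 M | 0.00120 M | 0.00400 M | 0.0100 M | 0.0300 M | 0.100 M |
| Ze | 0.35 M | 0.35 M | 0.350 M | 0.350 M | 0.350 M | 0.350 M | 0.350 M |
| remark | run made earlier | run made earlier |  |  |  |  |  |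
| time |  |  | 20 min | 20 min | 20 min | 20 min | 20 min |

- ochre (time / min: Uv / %, Qo / %): 2.00: 0.5, 100.0; 4.00: 0, 99.2; 6.00: 0.6, 97.4; 8.00: 0.1, 98.3; 10.0: 0, 100.4
- red (time / min: Uv / %, Qo / %): 0.833: 2.4, 44.1; 2.50: 6.9, 45.2; 5.00: 10.6, 44.2; 8.00: 16.9, 42.2; 10.0: 18.8, 40.8

(readings scatter by 1 percentage point)

- "hardly changes" means that all values lie within two and a half points (for a concentration: within two and a half percent of the largest)

1. amount of Uv at the end, in percent of the Qo charged for Wednesday's, Sunday's, Saturday's, Friday's, Thursday's, in this order
2. the shape of the row from first to last (falls all the way / rises all the way / rises, then falls / hardly changes / falls, then rises)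

**The puzzle.** At 0.833 min in the red run, Qo stood at 44.1% yet Uv stood at 2.4%, so I called the gap the hidden share h (charge minus Qo minus Uv), and it read 53.5%. By 10.0 min Uv had gained 16 percentage points, more than the 3.3 points that Qo lost, and h had dropped to 40.4%. I took h to be Qo stripped of a proton by Ve within moments, feeding Uv slowly. In the ochre run Ve was 1.00% of the Qo, about the scatter of 1 point, so a change of that size could hide in those flat readings, and they could not tell me whether anything had reacted.

**Capture time.** I defined the capture time τ, the hidden share divided by the rate at which Uv forms, and the red run gave 26.2 min. Ze is charged at 0.350 M in the flasks asked about, which exceeds the Qo charged, so I treated capture as pseudo-first-order with this one τ.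

**Both ends.** In Wednesday's flask Ve, at 0.00120 M, is the limiting reagent, and if all of it goes hidden, the share captured by 20 min is 1 − exp(−t/τ) = 53.3%, which gives me 0.457% Uv. For Thursday's flask the same sum, with all of Ve taken as hidden, gives 38.1%, but I expected less, since in the red run h read 53.5% with Ve charged at 114% of the Qo.

**The forecast.** It gave 0.5%, 1.6%, 3.9%, 10.6% and 26%, so rises all the way, on the ground that “Uv is therefore capped by the Ve charged”.

**The result.**

    Qo + Ve ⇌ Ul + Wy, settled at all times (K = 0.990)
    Ze + Wy ⇌ Uv (K = 6.80 /M, k = 0.140 /M/min)

The flasks gave 0.451%, 1.48%, 3.59%, 9.73% and 23.4%, so the row rises all the way. In Thursday's flask Wy, the hidden form, went from 30.5% at 10.0 min to 24.8% at 20.0 min. Taking the mid-time value over 20 min at the capture time τ gives 23.3% of the Qo charged, and Thursday's flask held 23.4%.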